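**Overview**

Ring atoms are numbered O1, C2 (CH3), C3 (CH2OH), C4 (CH2CO2R arm), C5 (CO2Me), C6 (enol ether CH).
Retrosynthetic cuts: the ring bond C3–C4, the O–CH2 bond of the hydroxytyrosol ester, the enol ether bond O1–C6, and the silyl ethers on the catechol and the CH2OH group.
Enabling feature: in the dihydropyran (O1, C2–C6) the C3–C4 bond joins a carbon carrying CH2OH, which can be the internal carbon of a terminal epoxide, to a carbon β to the side-chain ester carbonyl. C4, C5, C6, the CO2Me group and the CH2CO2 arm are together the untouched carbon skeleton of methyl coumalate.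
Forward order: the chain is joined first at O1–C6 (an epoxy alkoxide opens methyl coumalate), then at the side-chain ester (Mitsunobu reaction with bis-silylated hydroxytyrosol). The only ring is closed last at C3–C4 by a Cp2TiCl radical cyclization, and desilylation ends the route.
Stereochemistry: C2 is bought in (R)-but-3-en-2-ol and its C–O bond is never broken. C3 and C4 arise together in the ring closure under control of C2 (all-pseudo-equatorial half-chair, 2,3-trans and 3,4-trans). The epoxide carbon's configuration is erased at the radical stage.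

Key step: step 6

Remark: hydroxytyrosol, (R)-but-3-en-2-ol and methyl coumalate are taken as purchasable.

**Route**

Step 1
Reactants: 1 hydroxytyrosol, 2-(3,4-dihydroxyphenyl)ethanol
Product: 2 tert-butyl{2-[3,4-bis(tert-butyldimethylsilyloxy)phenyl]ethoxy}dimethylsilane
Conditions: TBSCl (3.5 equiv), imidazole, DMF, rt
Reagents that add atoms: tert-butyldimethylsilyl chloride, CC(C)(C)[Si](C)(C)Cl
Why: Exhaustive silylation under standard imidazole/DMF conditions masks the catechol, which would otherwise bind titanium in step 6 and compete as an acidic partner in step 5; no stereocentre is involved.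

Step 2
Reactants: 2 tert-butyl{2-[3,4-bis(tert-butyldimethylsilyloxy)phenyl]ethoxy}dimethylsilane
Product: 3 2-[3,4-bis(tert-butyldimethylsilyloxy)phenyl]ethanol
Conditions: PPTS (cat.), MeOH, rt
Reagents that add atoms: none
Why: Acid-catalysed methanolysis of silyl ethers is much faster at the more basic primary alkyl oxygen than at the two aryl oxygens, so selective solvolysis should free only the alcohol.

Step 3
Reactants: 4 (R)-but-3-en-2-ol
Product: 5 (2R,3S)-3,4-epoxybutan-2-ol, (1R)-1-[(2S)-oxiran-2-yl]ethanol
Conditions: Ti(OiPr)4 (0.2 equiv), D-(−)-diisopropyl tartrate (0.25 equiv), t-BuOOH (isooctane), 4 Å MS, CH2Cl2, −20 °C; non-aqueous work-up, distillation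
Reagents that add atoms: tert-butyl hydroperoxide, CC(C)(C)OO
Why: Sharpless asymmetric epoxidation of a secondary allylic alcohol in its matched pairing (R carbinol with the D-tartrate) should give the erythro epoxy alcohol with the new centre S, and this centre need not be pure because it becomes a planar radical in step 6.

Step 4
Reactants: 5 (2R,3S)-3,4-epoxybutan-2-ol; 6 methyl coumalate, methyl 2-oxo-2H-pyran-5-carboxylate
Product: 9 (2Z,4E)-5-methoxy-4-({(1R)-1-[(2S)-oxiran-2-yl]ethoxy}methylidene)-5-oxopent-2-enoic acid, via sodium alkoxide of the epoxy alcohol 7 (not isolated), via sodium carboxylate of the ring-opened acid 8 (not isolated)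
Conditions: NaN(SiMe3)2 (1.0 equiv), THF, −78 °C; then 6, −78 to −30 °C; cold dilute HCl to pH 4, EtOAc extraction, used at once
Reagents that add atoms: sodium bis(trimethylsilyl)amide, C[Si](C)(C)[N-][Si](C)(C)C.[Na+] (sodium, in 7 and 8 only)
Why: Conjugate addition–ring opening of a 2-pyranone by an alkoxide: the alkoxide adds at C6 (β to the ester, δ to the lactone carbonyl) and the ring O–C6 bond breaks to a carboxylate that resists further attack, the Z enoate being inherited from the ring, the alkoxymethylidene settling in its more stable E form (oxygen cis to the vinyl carbon), and both stereocentres of 5 being carried over because no bond to them is touched while low temperature in THF keeps Payne-type epoxide migration slow.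

Step 5
Reactants: 9 the epoxy dienoic acid; 3 2-[3,4-bis(tert-butyldimethylsilyloxy)phenyl]ethanol
Product: 10 1-{2-[3,4-bis(tert-butyldimethylsilyloxy)phenyl]ethyl} 5-methyl (2Z,4E)-4-({(1R)-1-[(2S)-oxiran-2-yl]ethoxy}methylidene)pent-2-enedioate
Conditions: PPh3, DIAD, THF, 0 °C
Reagents that add atoms: none
Why: Mitsunobu esterification: the acid protonates the PPh3–DIAD betaine and its carboxylate displaces the oxyphosphonium of the primary alcohol by SN2, so the acyl group is never activated (no re-closure to the pyranone), the epoxide, enol ether and aryl silyl ethers are left alone, and any drift of the enoate geometry is without consequence.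

Step 6
Reactants: 10 the epoxy dienoate diester
Product: 11 methyl (2R,3R,4S)-4-(2-{2-[3,4-bis(tert-butyldimethylsilyloxy)phenyl]ethoxy}-2-oxoethyl)-2-methyl-3-[(trimethylsilyloxy)methyl]-3,4-dihydro-2H-pyran-5-carboxylate
Conditions: Cp2TiCl2 (20 mol %), Mn dust, 2,4,6-collidinium chloride, TMSCl, 2,4,6-collidine, THF, rt, slow addition of 10; buffered work-up, Et3N-deactivated silica
Reagents that add atoms: chlorotrimethylsilane, C[Si](C)(C)Cl
Why: Cp2TiCl (trivalent titanium, formed and recycled from Cp2TiCl2 by zerovalent manganese) gives one electron to the terminal epoxide, which opens to the secondary radical at C3 with the oxygen left on CH2 as a titanium alkoxide; the nucleophilic radical adds to C4, the β-carbon of the enoate, the α-ester radical so formed is reduced by a second Cp2TiCl to a titanium enolate that collidinium protonates, and TMSCl caps the alkoxide, which releases titanium and shuts off δ-lactonization. The closest known reaction type is the titanocene chloride reductive epoxide opening followed by exo radical cyclization onto an α,β-unsaturated ester. The dihydropyran (O1, C2, C3, C4, C5, C6) closes at C3–C4 in the 6-exo-trig mode, the competing closures (four-membered ring at C6, 5-endo at C5, 7-endo at the α-carbon) being slow or electronically mismatched. C3 is set under control of C2: the radical is planar (the epoxide configuration is erased) and in the half-chair transition state the C2 methyl and the bulky CH2O–Ti group should both take pseudo-equatorial positions, hence 2,3-trans. C4 is set under control of C3 and, through it, C2: the enoate terminus should also sit pseudo-equatorial, on the face of C4 away from the CH2O–Ti group, hence 3,4-trans and the (2R,3R,4S) array. The step needs this all-trans diastereoselectivity and a ring closure that outruns capture of the C3 radical by titanium (which would end in β-elimination to an allyl ether); the first is secured by the C2 methyl group and the E enol ether that holds O1 cis to C4, the second by the electron-poor acceptor and the low stationary concentration of trivalent titanium under catalytic turnover with slow addition of 10.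

Step 7
Reactants: 11 the silyl-protected dihydropyran
Product: 12 methyl (2R,3R,4S)-4-{2-[2-(3,4-dihydroxyphenyl)ethoxy]-2-oxoethyl}-3-(hydroxymethyl)-2-methyl-3,4-dihydro-2H-pyran-5-carboxylate (target CNP0204147.1)
Conditions: Et3N·3HF, THF, 0 °C to rt
Reagents that add atoms: none
Why: Fluoride-driven desilylation under near-neutral, base-free conditions should remove the two aryl TBS ethers and the primary TMS ether as silyl fluorides, while the absence of base keeps the freed CH2OH from lactonizing onto the aryl-ethyl ester and the catechol from oxidizing; no stereocentre is touched.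

**Compound list**

1 | hydroxytyrosol, 2-(3,4-dihydroxyphenyl)ethanol | OCCc1ccc(O)c(O)c1 | starting material
2 | tert-butyl{2-[3,4-bis(tert-butyldimethylsilyloxy)phenyl]ethoxy}dimethylsilane | CC(C)(C)[Si](C)(C)OCCc1ccc(O[Si](C)(C)C(C)(C)C)c(O[Si](C)(C)C(C)(C)C)c1 | intermediate
3 | 2-[3,4-bis(tert-butyldimethylsilyloxy)phenyl]ethanol | OCCc1ccc(O[Si](C)(C)C(C)(C)C)c(O[Si](C)(C)C(C)(C)C)c1 | intermediate
4 | (R)-but-3-en-2-ol | C[C@@H](O)C=C | starting material
5 | (2R,3S)-3,4-epoxybutan-2-ol, (1R)-1-[(2S)-oxiran-2-yl]ethanol | C[C@@H](O)[C@@H]1CO1 | intermediate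
6 | methyl coumalate, methyl 2-oxo-2H-pyran-5-carboxylate | COC(=O)C1=COC(=O)C=C1 | starting material
7 | sodium (1R)-1-[(2S)-oxiran-2-yl]ethanolate | C[C@@H]([O-])[C@@H]1CO1.[Na+] | intermediate
8 | sodium (2Z,4E)-5-methoxy-4-({(1R)-1-[(2S)-oxiran-2-yl]ethoxy}methylidene)-5-oxopent-2-enoate | C[C@@H](O/C=C(/C(=O)OC)\C=C/C(=O)[O-])[C@@H]1CO1.[Na+] | intermediate
9 | (2Z,4E)-5-methoxy-4-({(1R)-1-[(2S)-oxiran-2-yl]ethoxy}methylidene)-5-oxopent-2-enoic acid | C[C@@H](O/C=C(/C(=O)OC)\C=C/C(=O)O)[C@@H]1CO1 | intermediate
10 | 1-{2-[3,4-bis(tert-butyldimethylsilyloxy)phenyl]ethyl} 5-methyl (2Z,4E)-4-({(1R)-1-[(2S)-oxiran-2-yl]ethoxy}methylidene)pent-2-enedioate | C[C@@H](O/C=C(/C(=O)OC)\C=C/C(=O)OCCc1ccc(O[Si](C)(C)C(C)(C)C)c(O[Si](C)(C)C(C)(C)C)c1)[C@@H]1CO1 | intermediate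
11 | methyl (2R,3R,4S)-4-(2-{2-[3,4-bis(tert-butyldimethylsilyloxy)phenyl]ethoxy}-2-oxoethyl)-2-methyl-3-[(trimethylsilyloxy)methyl]-3,4-dihydro-2H-pyran-5-carboxylate | COC(=O)C1=CO[C@H](C)[C@@H](CO[Si](C)(C)C)[C@@H]1CC(=O)OCCc1ccc(O[Si](C)(C)C(C)(C)C)c(O[Si](C)(C)C(C)(C)C)c1 | intermediate
12 | methyl (2R,3R,4S)-4-{2-[2-(3,4-dihydroxyphenyl)ethoxy]-2-oxoethyl}-3-(hydroxymethyl)-2-methyl-3,4-dihydro-2H-pyran-5-carboxylate | COC(=O)C1=CO[C@H](C)[C@@H](CO)[C@@H]1CC(=O)OCCc1ccc(O)c(O)c1 | target

**Step count**

Total step count: 7.
Longest linear sequence: 5 steps (steps 3, 4, 5, 6, 7 from 4; the arm from 1 through steps 1, 2, 5, 6, 7 is equally long).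

**Steps most likely to fail**

Step 6. The C3 radical may be captured by a second trivalent titanium centre and lose its β-oxygen, or be quenched before it closes, or the closure may discriminate poorly between the two faces of the enoate. The fallback sets out from 10 and comes back at 12; it generates the same C3 radical in a tin hydride chain, with no metal on carbon or oxygen and a bulky silyl ether on the CH2O arm. The epoxide of 10 would be opened at its CH2 terminus with water under catalysis by (salen)Co(OAc) (trivalent cobalt, matched enantiomer; salen = N,N'-bis(3,5-di-tert-butylsalicylidene)cyclohexane-1,2-diaminate) to give the vicinal diol F1. TBSCl and imidazole would silylate the primary hydroxyl to the mono-silyl ether F2. PhOC(S)Cl, pyridine and DMAP would convert the secondary hydroxyl into the phenyl thionocarbonate F3. Slow addition of Bu3SnH with AIBN in benzene at 80 °C should cleave the C3–O bond homolytically (Barton–McCombie-type radical generation), and 6-exo closure onto C4 should give the tris-TBS dihydropyran F4. Et3N·3HF, with a longer reaction time for the alkyl TBS ether, would then give 12.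

Step 4. The epoxide may migrate within the alkoxide (Payne rearrangement), or the alkoxide may open another epoxide before it reaches the pyranone. The fallback sets out from 4, 6 and 3 and comes back at 10; the epoxide is introduced only after the enol ether and the ester are in place. Alcohol 4 would be deprotonated with NaN(SiMe3)2 to sodium (R)-but-3-en-2-olate F5. This would open 6 under the conditions of step 4 to the sodium alkenyl dienoate F6 and, after acidification, the alkene acid F7. Mitsunobu esterification with 3 as in step 5 would give the alkene ester F8. mCPBA (NaHCO3, CH2Cl2, rt) should then epoxidize the terminal alkene, the only one not deactivated by conjugation with an ester, to 10 together with its epoxide epimer F9. Both would give the same planar C3 radical in step 6.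

Step 5. On concentration the free acid 9 may open its own or a neighbouring epoxide, and PPh3 may add to the dienoate, so that the esterification stalls. The fallback sets out from 3 and 8 and comes back at 10; the acid is never liberated. Alcohol 3 would be converted by the Appel reaction (I2, PPh3, imidazole, CH2Cl2) into the aryl-ethyl iodide F10. The THF solution of the sodium carboxylate 8 from step 4 would be diluted with DMF and alkylated with F10 at rt (carboxylate SN2) to give 10.

**Further compounds**

F1 | step 6 | 1-{2-[3,4-bis(tert-butyldimethylsilyloxy)phenyl]ethyl} 5-methyl (2Z,4E)-4-({[(2R,3S)-3,4-dihydroxybutan-2-yl]oxy}methylidene)pent-2-enedioate | C[C@@H](O/C=C(/C(=O)OC)\C=C/C(=O)OCCc1ccc(O[Si](C)(C)C(C)(C)C)c(O[Si](C)(C)C(C)(C)C)c1)[C@@H](O)CO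
F2 | step 6 | 1-{2-[3,4-bis(tert-butyldimethylsilyloxy)phenyl]ethyl} 5-methyl (2Z,4E)-4-({[(2R,3S)-4-(tert-butyldimethylsilyloxy)-3-hydroxybutan-2-yl]oxy}methylidene)pent-2-enedioate | C[C@@H](O/C=C(/C(=O)OC)\C=C/C(=O)OCCc1ccc(O[Si](C)(C)C(C)(C)C)c(O[Si](C)(C)C(C)(C)C)c1)[C@@H](O)CO[Si](C)(C)C(C)(C)C
F3 | step 6 | 1-{2-[3,4-bis(tert-butyldimethylsilyloxy)phenyl]ethyl} 5-methyl (2Z,4E)-4-({[(2R,3S)-4-(tert-butyldimethylsilyloxy)-3-(phenoxycarbonothioyloxy)butan-2-yl]oxy}methylidene)pent-2-enedioate | C[C@@H](O/C=C(/C(=O)OC)\C=C/C(=O)OCCc1ccc(O[Si](C)(C)C(C)(C)C)c(O[Si](C)(C)C(C)(C)C)c1)[C@@H](OC(=S)Oc1ccccc1)CO[Si](C)(C)C(C)(C)C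
F4 | step 6 | methyl (2R,3R,4S)-4-(2-{2-[3,4-bis(tert-butyldimethylsilyloxy)phenyl]ethoxy}-2-oxoethyl)-3-[(tert-butyldimethylsilyloxy)methyl]-2-methyl-3,4-dihydro-2H-pyran-5-carboxylate | COC(=O)C1=CO[C@H](C)[C@@H](CO[Si](C)(C)C(C)(C)C)[C@@H]1CC(=O)OCCc1ccc(O[Si](C)(C)C(C)(C)C)c(O[Si](C)(C)C(C)(C)C)c1
F5 | step 4 | sodium (R)-but-3-en-2-olate | C[C@@H]([O-])C=C.[Na+]
F6 | step 4 | sodium (2Z,4E)-4-({[(2R)-but-3-en-2-yl]oxy}methylidene)-5-methoxy-5-oxopent-2-enoate | C[C@@H](O/C=C(/C(=O)OC)\C=C/C(=O)[O-])C=C.[Na+]
F7 | step 4 | (2Z,4E)-4-({[(2R)-but-3-en-2-yl]oxy}methylidene)-5-methoxy-5-oxopent-2-enoic acid | C[C@@H](O/C=C(/C(=O)OC)\C=C/C(=O)O)C=C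
F8 | step 4 | 1-{2-[3,4-bis(tert-butyldimethylsilyloxy)phenyl]ethyl} 5-methyl (2Z,4E)-4-({[(2R)-but-3-en-2-yl]oxy}methylidene)pent-2-enedioate | C[C@@H](O/C=C(/C(=O)OC)\C=C/C(=O)OCCc1ccc(O[Si](C)(C)C(C)(C)C)c(O[Si](C)(C)C(C)(C)C)c1)C=C
F9 | step 4 | 1-{2-[3,4-bis(tert-butyldimethylsilyloxy)phenyl]ethyl} 5-methyl (2Z,4E)-4-({(1R)-1-[(2R)-oxiran-2-yl]ethoxy}methylidene)pent-2-enedioate | C[C@@H](O/C=C(/C(=O)OC)\C=C/C(=O)OCCc1ccc(O[Si](C)(C)C(C)(C)C)c(O[Si](C)(C)C(C)(C)C)c1)[C@H]1CO1
F10 | step 5 | [4-(2-iodoethyl)-1,2-phenylene]bis(oxy)bis(tert-butyldimethylsilane) | ICCc1ccc(O[Si](C)(C)C(C)(C)C)c(O[Si](C)(C)C(C)(C)C)c1
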